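## The problem

Target 27 is the 3-hydroxy-4-methoxybenzoate of a daucane-type sesquiterpene diol in which a cyclopentane and a cycloheptene are fused cis along the C3a–C8a bond. Locants of the target name are used in the discussion: C3 carries the hydroxyl and the isopropyl group, C3a the ring-fusion hydrogen, C4 the ester oxygen, C5=C6 is the alkene with its methyl on C6, and C8a is the methyl-bearing fusion carbon. There are four stereocentres: C3, C3a and C4 are contiguous, and the all-carbon quaternary C8a adjoins C3a. C8a has no neighbouring function through which it could be corrected, so it must be set first and in absolute terms. C3a can then be tied to it as the cis fusion, and in the folded bicycle C3 and C4 can be set by reagents approaching the convex face, because the isopropyl group and H4 lie on the face of H3a and the angular methyl while both oxygens lie on the concave face. The fragile parts are the allylic ester at C4 beside a trisubstituted alkene (ionisation, elimination), the tertiary alcohol at C3 (retro-aldol cleavage and dehydration whenever C4 is a ketone) and the free phenol. The enabling feature is the seven-membered ring: with a ketone at C3 and unsaturation at C3a=C4 and C7=C8 it is a 1,4-cycloheptadiene fused to a cyclopentanone, which is what a cis-divinylcyclopropane gives on Cope rearrangement. The cyclopropane required (C3a, C8a, C8) is the adduct of a carbenoid at C3a and a C8a=C8 alkene held together by C1–C2 and the C3 carbonyl, so both rings and C8a can come from one acyclic diazo ketone. What remains afterwards is to move the oxidation pattern from C3 ketone, C3a=C4, C7=C8 to C3 carbinol, C4 oxygen, C5=C6.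

## Retrosynthesis

**27 ⇒ 26 ⇒ 21 + 24.** The two O–Si bonds and then the ester C–O bond at C4 are cut. Esterifying last keeps the ionisable allylic ester out of every basic and redox step; acylating before the alkene is formed would expose the ester to the strong base of the dehydrogenation. The precursors are alcohol 21 and silyl-protected acid 24, one step from acid 22. The forward steps must acylate a hindered secondary allylic alcohol without ionising it and remove both silyl groups of 26 in one fluoride treatment.

**21 ⇒ 20 ⇒ 18 ⇒ 17 ⇒ 16.** The C4–H bond and the C5=C6 π bond are cut. The alkene can be placed regiospecifically only from a C4 ketone, because the other α carbon (C3a) has no β hydrogen available; C4 therefore passes through the ketone level and its configuration is set last, by hydride. This removes the alkene and the C4 stereocentre and makes the configuration of C6 in 16 irrelevant. The forward reactions must enolise toward C5, keep the tertiary aldol intact (hence silyl ether 18) and reduce 20 from the convex face.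

**16 ⇒ 15 ⇒ 14 + 2.** The bond between C3 and the three-carbon side chain is cut, and the side chain is brought in as an isopropenyl group. An alkenyl Grignard reagent has no β-hydride to transfer and is less hindered than the isopropyl reagent. It is the same reagent 2 that opens the route, and one hydrogenation (15 to 16) then saturates both the side chain and the ring alkene left by the key step. The addition must take place on the convex face of 14, anti to C4.

**14 ⇒ 12.** The C4–O and C3a–H bonds are cut, which is a conjugate hydration of the enone of 12. A one-flask conjugate borylation and oxidation is preferred to the two-step epoxidation and reductive opening, and it leaves the isolated ring alkene alone. It must deliver the cis ring fusion when the enolate is protonated.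

**12 ⇒ 11 ⇒ 10.** The C5–C6 bond (through the Cope rearrangement of 11) and the C3a–C8a and C3a–C8 bonds (through the cyclopropanation) are cut, which opens both rings to the acyclic vinyl diazo ketone 10. No other cut removes two rings, a quaternary centre and all chirality in one operation. The forward step needs face selection at the trisubstituted alkene by a chiral dirhodium catalyst and a cis arrangement of the two alkenyl groups on the cyclopropane.

**10 ⇒ 9 ⇒ 7 + 8.** The diazo group is removed, then the C3–C3a bond is cut between an acyl unit and an allyl nucleophile. The allyl ketone 9 has one doubly activated methylene, which directs the diazo transfer. A Weinreb amide is chosen over the ester so that the allyl reagent adds only once.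

**7 ⇒ 6 ⇒ 3 + 4, and 3 ⇒ 1 + 2.** The C1–C2 bond is cut by a Johnson–Claisen rearrangement, which creates the (E)-trisubstituted C8a=C8 alkene and the conjugated diene together. The bis-allylic alcohol 3 comes from aldehyde 1 and Grignard reagent 2. This pairing is preferred to the reversed one because 1 is a single geometric isomer, whereas a propenyl metal reagent would be a mixture. The rearrangement must go through the isopropenyl arm of 3.

## Roads not taken

**Alternative 1:** The seven-membered ring is cut at C5–C6 and C8–C8a, giving the enantiopure cyclopentenyl siloxydiene A2 (C3 carbinol already present, from the chiral pool) and methyl 2-diazobut-3-enoate A3. A chiral dirhodium carboxylate would convert A3 into a vinylcarbenoid that cyclopropanates the terminal siloxy alkene of A2, and Cope rearrangement would give cycloheptadiene A1.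
- Merits: it is convergent, it uses the substrate class for which asymmetric vinylcarbenoid chemistry is best developed, and C3 and the C4 oxygen (as a silyl enol ether) are in place from the start. In these respects it is better than the chosen plan, which spends steps 7 to 12 moving oxygen.
- Weak points: C8a is formed in the Cope step at a fully substituted alkene terminus, one of whose substituents must point into the boat transition state. Its configuration depends on a match between the C3 centre and the catalyst. The ester on C6 of A1 must be reduced to a methyl group and the alkene moved, and A2 needs its own multi-step synthesis.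
- Against this the chosen plan sets a methyl group carried in as such, C8a fixed in the cyclopropanation, and an achiral precursor made in five steps.

**Alternative 2:** The five-membered ring is cut at C1–C8a and C3–C3a, leaving the symmetric 3,6-dimethylcyclohepta-2,6-dien-1-one A5 and 1-(propan-2-yl)cyclopropan-1-ol A6. A zinc homoenolate from A6, with a copper catalyst and a chiral phosphoramidite, would add to one enone of A5, and the enolate would close by aldol reaction onto the isopropyl ketone to give hydroxy enone A4.
- Merits: A4 is the desilylated form of 20, three steps from 27, with C8a, C3 and C3a set at once and no oxidation-level corrections. On step count this road is clearly better than the chosen plan.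
- Weak points: conjugate addition of a ketone homoenolate to a β,β-disubstituted cycloheptenone that creates a quaternary centre enantioselectively is not an established reaction class. The aldol onto a hindered isopropyl ketone is reversible, the C3 configuration rests on an untested transition state, and the second enone can react as well.
- The chosen plan offers only known reaction classes and a key step with close precedent; if the annulation were demonstrated, it would be the better route.

**Alternative 3:** The C3a–C8a bond is made by rearrangement: in the trans-fused decalin hydroxy mesylate A8 the tertiary alkoxide would drive migration of the methyl-bearing angular carbon to the mesylate carbon, giving the cis-fused hydroazulenone A7.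
- Merits: the shift is stereospecific, and the quaternary centre can come from an organocatalytic Robinson annulation with reliable absolute control. This is more secure than catalyst-controlled cyclopropanation of a diazo ketone. The C4 ketone is also delivered directly.
- Weak points: A8 has five defined stereocentres and requires a long linear sequence. C3 arrives as a protected secondary alcohol that must be deprotected, oxidised and alkylated in the presence of the C4 ketone.
- The chosen plan answers with a core formed in one step from a five-step acyclic precursor and with a downstream enzymatic resolution as insurance for the absolute configuration.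

Key step: step 6

Assumption: Rh2(PTAD)4 is used as whichever enantiomer delivers the carbenoid to the alkene face that gives (1R,5S,6S)-11.

## Steps

Step 1
Reactants: 1 (E)-but-2-enal; 2 isopropenylmagnesium bromide
Product: 3 (4E)-2-methylhexa-1,4-dien-3-ol (racemic)
Conditions: THF, −78 → 0 °C; aq. NH4Cl
Reagents that add atoms: none
Why: 1,2-addition of a Grignard reagent to an enal; the (E) alkene is brought in from 1 as a single geometric isomer, and the carbinol centre may be racemic because it becomes sp2 in step 2.

Step 2
Reactants: 3 (4E)-2-methylhexa-1,4-dien-3-ol; 4 triethyl orthoacetate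
Product: 6 ethyl (4E,6E)-4-methylocta-4,6-dienoate, via ketene acetal 5 (not isolated)
Conditions: 4 (excess), EtCO2H (cat.), 140 °C, EtOH distilled off
Reagents that add atoms: none
Why: Johnson–Claisen rearrangement; a chair transition state with the propenyl group equatorial gives the (4E) trisubstituted alkene. The shift should use the unsubstituted CH2 terminus of the isopropenyl arm rather than the methyl-bearing terminus of the propenyl arm, leaving the (E)-propenyl group as the second alkene of the diene.

Step 3
Reactants: 6 ethyl (4E,6E)-4-methylocta-4,6-dienoate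
Product: 7 (4E,6E)-N-methoxy-N,4-dimethylocta-4,6-dienamide
Conditions: MeNH(OMe)·HCl, iPrMgCl, THF, −20 → 0 °C
Reagents that add atoms: N,O-dimethylhydroxylamine hydrochloride, CNOC.Cl
Why: aminolysis of the ester by the chloromagnesium amide of N,O-dimethylhydroxylamine (Weinreb amide formation); the diene is a spectator.

Step 4
Reactants: 7 (4E,6E)-N-methoxy-N,4-dimethylocta-4,6-dienamide; 8 allylmagnesium bromide
Product: 9 (7E,9E)-7-methylundeca-1,7,9-trien-4-one
Conditions: THF, −78 °C; cold aq. NH4Cl
Reagents that add atoms: none
Why: acyl substitution of a Weinreb amide; the chelated tetrahedral intermediate persists until work-up, so the allyl group adds once, and the cold, weakly acidic quench keeps the alkene in the β,γ position.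

Step 5
Reactants: 9 (7E,9E)-7-methylundeca-1,7,9-trien-4-one
Product: 10 (7E,9E)-3-diazo-7-methylundeca-1,7,9-trien-4-one
Conditions: 4-AcNHC6H4SO2N3, DBU, MeCN, 0 °C; used at once
Reagents that add atoms: 4-acetamidobenzenesulfonyl azide, CC(=O)Nc1ccc(cc1)S(=O)(=O)N=[N+]=[N-]
Why: Regitz diazo transfer to the one methylene activated by both the carbonyl and the vinyl group (the dienolate reacts with the sulfonyl azide at its α carbon); the other α methylene is far less acidic. The product is kept cold and used directly because vinyl diazo ketones cyclise to pyrazoles on standing.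

Step 6
Reactants: 10 (7E,9E)-3-diazo-7-methylundeca-1,7,9-trien-4-one
Product: 12 (3aS,6S)-3a,6-dimethyl-3,3a,6,7-tetrahydroazulen-1(2H)-one, via divinylcyclopropane 11 (not isolated)
Conditions: Rh2(PTAD)4 (1 mol %) of the handedness that gives (1R,5S,6S)-11, pentane, −40 → 20 °C, slow addition of 10; then toluene, 80 °C
Reagents that add atoms: none
Why: Loss of N2 at the divalent rhodium centre gives a donor/acceptor vinylcarbenoid that adds in a concerted, asynchronous way to the nearer, trisubstituted alkene (C7=C8 of 10), and the cis-divinylcyclopropane 11 then undergoes a [3,3] shift through a boat transition state; the closest known reaction type is the tandem cyclopropanation/Cope rearrangement (formal (4+3) cycloaddition) of vinylcarbenoids with dienes in its intramolecular diazo ketone form. The five-membered ring closes in the cyclopropanation itself, the two-carbon tether delivering the carbenoid to the alkene as a bicyclo[3.1.0]hexan-2-one. The seven-membered ring is not closed end to end but grows out of the cyclopropane by ring expansion, the C5–C6 bond (target locants) forming as the C3a–C8 cyclopropane bond breaks with release of ring strain. The quaternary centre (C3a of 12) is fixed in the cyclopropanation by the chiral carboxylate ligands of the catalyst, which select one face of the achiral alkene. The methyl-bearing centre C6 of 12 follows from the (E) geometry of the distal alkene and the boat geometry, is defined only relative to the quaternary centre, and is erased in step 12. The step needs attack at the proximal and not the distal alkene (the tether allows only the five-membered closure), a cis relation of the two alkenyl groups (the (7E) geometry places the propenyl group on the face of the bridgehead vinyl group) and carbenoid formation faster than cyclisation of 10 to a pyrazole (immediate use, slow addition, non-polar solvent). The angular methyl lies on the face of both alkenyl groups and should slow the Cope step, hence the warming.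

Step 7
Reactants: 12 (3aS,6S)-3a,6-dimethyl-3,3a,6,7-tetrahydroazulen-1(2H)-one
Product: 14 (3aS,6S,8R,8aS)-8-hydroxy-3a,6-dimethyl-3,3a,6,7,8,8a-hexahydroazulen-1(2H)-one, via pinacolboryl ketone 13 (not isolated)
Conditions: CuCl (5 mol %), Xantphos, NaOtBu (cat.), B2pin2, MeOH, THF, 20 °C; then NaBO3·4H2O, THF–H2O
Reagents that add atoms: sodium perborate tetrahydrate, O=BO[O-].[Na+]
Why: copper-catalysed conjugate borylation of the enone, then oxidation of the C–B bond with retention; the unactivated ring alkene does not react with the boryl copper species. Boron should add to C8 on the face away from the axial angular methyl and the enolate is then protonated anti to the new C–B bond, on the methyl face, which gives the cis ring fusion, also the arrangement expected to be favoured at equilibrium. The C8 carbinol centre is of no consequence because it is oxidised in step 10.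

Step 8
Reactants: 14 (3aS,6S,8R,8aS)-8-hydroxy-3a,6-dimethyl-3,3a,6,7,8,8a-hexahydroazulen-1(2H)-one; 2 isopropenylmagnesium bromide
Product: 15 (1S,3aS,6S,8R,8aS)-3a,6-dimethyl-1-(prop-1-en-2-yl)-1,2,3,3a,6,7,8,8a-octahydroazulene-1,8-diol
Conditions: 2 (4 equiv), CeCl3, THF, −78 → 0 °C
Reagents that add atoms: none
Why: organocerium-type 1,2-addition to the cyclopentanone on the convex face of the cis-fused bicycle, anti to C8 on the neighbouring ring-fusion carbon; this places the isopropenyl group cis to H8a and the angular methyl and the new hydroxyl on the concave face. CeCl3 keeps the reagent from enolising the ketone or fragmenting the aldolate.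

Step 9
Reactants: 15 (1S,3aS,6S,8R,8aS)-3a,6-dimethyl-1-(prop-1-en-2-yl)-1,2,3,3a,6,7,8,8a-octahydroazulene-1,8-diol
Product: 16 (1R,3aR,6R,8R,8aS)-3a,6-dimethyl-1-(propan-2-yl)decahydroazulene-1,8-diol
Conditions: H2 (1 atm), PtO2, EtOAc, 20 °C
Reagents that add atoms: none
Why: catalytic hydrogenation saturates the 1,1-disubstituted side-chain alkene and the cis-disubstituted ring alkene in one operation without forming a stereocentre; platinum is chosen over palladium to avoid hydrogenolysis of the tertiary allylic C–O bond.

Step 10
Reactants: 16 (1R,3aR,6R,8R,8aS)-3a,6-dimethyl-1-(propan-2-yl)decahydroazulene-1,8-diol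
Product: 17 (3R,3aR,6R,8aR)-3-hydroxy-6,8a-dimethyl-3-(propan-2-yl)octahydroazulen-4(1H)-one
Conditions: Dess–Martin periodinane, pyridine, CH2Cl2, 0 → 20 °C
Reagents that add atoms: none
Why: Dess–Martin oxidation takes the secondary alcohol to the ketone and leaves the tertiary alcohol alone; the buffered, non-basic medium should avoid retro-aldol cleavage, dehydration and epimerisation of the ring-fusion centre.

Step 11
Reactants: 17 (3R,3aR,6R,8aR)-3-hydroxy-6,8a-dimethyl-3-(propan-2-yl)octahydroazulen-4(1H)-one
Product: 18 (3R,3aR,6R,8aR)-6,8a-dimethyl-3-(propan-2-yl)-3-[(triethylsilyl)oxy]octahydroazulen-4(1H)-one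
Conditions: Et3SiOTf, 2,6-lutidine, CH2Cl2, −78 → 0 °C
Reagents that add atoms: triethylsilyl trifluoromethanesulfonate, CC[Si](CC)(CC)OS(=O)(=O)C(F)(F)F
Why: silylation of the hindered tertiary alcohol with a silyl triflate; the ether prevents alkoxide formation and hence retro-aldol cleavage under the strong base of step 12.

Step 12
Reactants: 18 (3R,3aR,6R,8aR)-6,8a-dimethyl-3-(propan-2-yl)-3-[(triethylsilyl)oxy]octahydroazulen-4(1H)-one
Product: 20 (3R,3aR,8aR)-6,8a-dimethyl-3-(propan-2-yl)-3-[(triethylsilyl)oxy]-2,3,3a,7,8,8a-hexahydroazulen-4(1H)-one, via trimethylsilyl enol ether 19 (not isolated)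
Conditions: LiN(iPr)2, Me3SiCl, THF, −78 °C; then Pd(OAc)2, MeCN, 20 °C
Reagents that add atoms: none
Why: Saegusa–Ito dehydrogenation; the amide base removes a proton from the accessible C5 methylene rather than from the ring-fusion methine flanked by two quaternary carbons, and divalent palladium converts the silyl enol ether into the enone by β-hydride elimination from C6. Only this side of the ketone has a β hydrogen, so the alkene can form only at C5=C6, and the C6 stereocentre left by the Cope step disappears.

Step 13
Reactants: 20 (3R,3aR,8aR)-6,8a-dimethyl-3-(propan-2-yl)-3-[(triethylsilyl)oxy]-2,3,3a,7,8,8a-hexahydroazulen-4(1H)-one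
Product: 21 (3R,3aS,4R,8aR)-6,8a-dimethyl-3-(propan-2-yl)-3-[(triethylsilyl)oxy]-1,2,3,3a,4,7,8,8a-octahydroazulen-4-ol
Conditions: NaBH4, CeCl3·7H2O, MeOH, −78 °C
Reagents that add atoms: none
Why: Luche 1,2-reduction of the enone; hydride is expected to enter from the convex face (that of H3a and the angular methyl), the concave face being screened by the triethylsilyloxy group on C3, so the new hydroxyl is placed on the concave face as (4R).

Step 14
Reactants: 22 3-hydroxy-4-methoxybenzoic acid (isovanillic acid)
Product: 24 3-[(tert-butyldimethylsilyl)oxy]-4-methoxybenzoic acid, via bis-silyl derivative 23 (not isolated)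
Conditions: tBuMe2SiCl (2.5 equiv), imidazole, DMF, 20 °C; then AcOH–THF–H2O
Reagents that add atoms: tert-butyldimethylsilyl chloride, CC(C)(C)[Si](C)(C)Cl
Why: silylation of both acidic hydroxyls followed by selective hydrolysis of the labile silyl ester; the aryl silyl ether masks the phenol during the acylation.

Step 15
Reactants: 21 (3R,3aS,4R,8aR)-6,8a-dimethyl-3-(propan-2-yl)-3-[(triethylsilyl)oxy]-1,2,3,3a,4,7,8,8a-octahydroazulen-4-ol; 24 3-[(tert-butyldimethylsilyl)oxy]-4-methoxybenzoic acid
Product: 26 (3R,3aS,4R,8aR)-6,8a-dimethyl-3-(propan-2-yl)-3-[(triethylsilyl)oxy]-1,2,3,3a,4,7,8,8a-octahydroazulen-4-yl 3-[(tert-butyldimethylsilyl)oxy]-4-methoxybenzoate, via mixed anhydride 25 (not isolated)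
Conditions: 24, 2,4,6-trichlorobenzoyl chloride, Et3N, toluene, 20 °C; then 21, DMAP, 20 → 40 °C
Reagents that add atoms: none
Why: Yamaguchi esterification; DMAP attacks the mixed anhydride at the carbonyl not flanked by two ortho chlorines, and the acylpyridinium ion acylates the hindered secondary allylic alcohol at oxygen, so C4 keeps its configuration.

Step 16
Reactants: 26 (3R,3aS,4R,8aR)-6,8a-dimethyl-3-(propan-2-yl)-3-[(triethylsilyl)oxy]-1,2,3,3a,4,7,8,8a-octahydroazulen-4-yl 3-[(tert-butyldimethylsilyl)oxy]-4-methoxybenzoate
Product: 27 (3R,3aS,4R,8aR)-3-hydroxy-6,8a-dimethyl-3-(propan-2-yl)-1,2,3,3a,4,7,8,8a-octahydroazulen-4-yl 3-hydroxy-4-methoxybenzoate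
Conditions: Bu4NF, AcOH, THF, 0 → 20 °C
Reagents that add atoms: none
Why: fluoride cleaves the aryl silyl ether and the tertiary triethylsilyl ether in one operation; buffering with acetic acid keeps the medium from becoming basic enough for acyl migration or ester cleavage, and no acid strong enough to ionise the allylic ester is present.

## Compound list

1 | (E)-but-2-enal (crotonaldehyde) | C/C=C/C=O | starting material
2 | isopropenylmagnesium bromide (prop-1-en-2-ylmagnesium bromide) | C=C(C)[Mg]Br | starting material
3 | (4E)-2-methylhexa-1,4-dien-3-ol, racemic | C=C(C)C(O)/C=C/C | intermediate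
4 | triethyl orthoacetate | CCOC(C)(OCC)OCC | starting material
5 | (4E)-3-[(1-ethoxyethenyl)oxy]-2-methylhexa-1,4-diene, racemic | C=C(OCC)OC(C(C)=C)/C=C/C | intermediate
6 | ethyl (4E,6E)-4-methylocta-4,6-dienoate | CCOC(=O)CC/C(C)=C/C=C/C | intermediate
7 | (4E,6E)-N-methoxy-N,4-dimethylocta-4,6-dienamide | CON(C)C(=O)CC/C(C)=C/C=C/C | intermediate
8 | allylmagnesium bromide | C=CC[Mg]Br | starting material
9 | (7E,9E)-7-methylundeca-1,7,9-trien-4-one | C=CCC(=O)CC/C(C)=C/C=C/C | intermediate
10 | (7E,9E)-3-diazo-7-methylundeca-1,7,9-trien-4-one | C=CC(=[N+]=[N-])C(=O)CC/C(C)=C/C=C/C | intermediate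
11 | (1R,5S,6S)-1-ethenyl-5-methyl-6-[(1E)-prop-1-en-1-yl]bicyclo[3.1.0]hexan-2-one | O=C1CC[C@@]2(C)[C@H](/C=C/C)[C@@]12C=C | intermediate
12 | (3aS,6S)-3a,6-dimethyl-3,3a,6,7-tetrahydroazulen-1(2H)-one | O=C1CC[C@@]2(C)C=C[C@@H](C)CC=C12 | intermediate
13 | (3aS,6S,8R,8aR)-3a,6-dimethyl-8-(4,4,5,5-tetramethyl-1,3,2-dioxaborolan-2-yl)-3,3a,6,7,8,8a-hexahydroazulen-1(2H)-one | O=C1CC[C@@]2(C)C=C[C@@H](C)C[C@@H](B3OC(C)(C)C(C)(C)O3)[C@@H]12 | intermediate
14 | (3aS,6S,8R,8aS)-8-hydroxy-3a,6-dimethyl-3,3a,6,7,8,8a-hexahydroazulen-1(2H)-one | O=C1CC[C@@]2(C)C=C[C@@H](C)C[C@@H](O)[C@@H]12 | intermediate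
15 | (1S,3aS,6S,8R,8aS)-3a,6-dimethyl-1-(prop-1-en-2-yl)-1,2,3,3a,6,7,8,8a-octahydroazulene-1,8-diol | O[C@@]1(C(C)=C)CC[C@@]2(C)C=C[C@@H](C)C[C@@H](O)[C@@H]12 | intermediate
16 | (1R,3aR,6R,8R,8aS)-3a,6-dimethyl-1-(propan-2-yl)decahydroazulene-1,8-diol | O[C@@]1(C(C)C)CC[C@@]2(C)CC[C@@H](C)C[C@@H](O)[C@@H]12 | intermediate
17 | (3R,3aR,6R,8aR)-3-hydroxy-6,8a-dimethyl-3-(propan-2-yl)octahydroazulen-4(1H)-one | O[C@@]1(C(C)C)CC[C@@]2(C)CC[C@@H](C)CC(=O)[C@@H]12 | intermediate
18 | (3R,3aR,6R,8aR)-6,8a-dimethyl-3-(propan-2-yl)-3-[(triethylsilyl)oxy]octahydroazulen-4(1H)-one | CC[Si](CC)(CC)O[C@@]1(C(C)C)CC[C@@]2(C)CC[C@@H](C)CC(=O)[C@@H]12 | intermediate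
19 | triethyl{[(3R,3aS,6R,8aR)-6,8a-dimethyl-3-(propan-2-yl)-4-[(trimethylsilyl)oxy]-1,2,3,3a,6,7,8,8a-octahydroazulen-3-yl]oxy}silane | CC[Si](CC)(CC)O[C@@]1(C(C)C)CC[C@@]2(C)CC[C@@H](C)C=C(O[Si](C)(C)C)[C@@H]12 | intermediate
20 | (3R,3aR,8aR)-6,8a-dimethyl-3-(propan-2-yl)-3-[(triethylsilyl)oxy]-2,3,3a,7,8,8a-hexahydroazulen-4(1H)-one | CC[Si](CC)(CC)O[C@@]1(C(C)C)CC[C@@]2(C)CCC(C)=CC(=O)[C@@H]12 | intermediate
21 | (3R,3aS,4R,8aR)-6,8a-dimethyl-3-(propan-2-yl)-3-[(triethylsilyl)oxy]-1,2,3,3a,4,7,8,8a-octahydroazulen-4-ol | CC[Si](CC)(CC)O[C@@]1(C(C)C)CC[C@@]2(C)CCC(C)=C[C@@H](O)[C@@H]12 | intermediate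
22 | 3-hydroxy-4-methoxybenzoic acid (isovanillic acid) | COc1ccc(C(=O)O)cc1O | starting material
23 | tert-butyldimethylsilyl 3-[(tert-butyldimethylsilyl)oxy]-4-methoxybenzoate | COc1ccc(C(=O)O[Si](C)(C)C(C)(C)C)cc1O[Si](C)(C)C(C)(C)C | intermediate
24 | 3-[(tert-butyldimethylsilyl)oxy]-4-methoxybenzoic acid | COc1ccc(C(=O)O)cc1O[Si](C)(C)C(C)(C)C | intermediate
25 | 3-[(tert-butyldimethylsilyl)oxy]-4-methoxybenzoic 2,4,6-trichlorobenzoic anhydride | COc1ccc(C(=O)OC(=O)c2c(Cl)cc(Cl)cc2Cl)cc1O[Si](C)(C)C(C)(C)C | intermediate
26 | (3R,3aS,4R,8aR)-6,8a-dimethyl-3-(propan-2-yl)-3-[(triethylsilyl)oxy]-1,2,3,3a,4,7,8,8a-octahydroazulen-4-yl 3-[(tert-butyldimethylsilyl)oxy]-4-methoxybenzoate | COc1ccc(C(=O)O[C@@H]2C=C(C)CC[C@]3(C)CC[C@@](O[Si](CC)(CC)CC)(C(C)C)[C@H]23)cc1O[Si](C)(C)C(C)(C)C | intermediate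
27 | (3R,3aS,4R,8aR)-3-hydroxy-6,8a-dimethyl-3-(propan-2-yl)-1,2,3,3a,4,7,8,8a-octahydroazulen-4-yl 3-hydroxy-4-methoxybenzoate | COc1ccc(C(=O)O[C@@H]2C=C(C)CC[C@]3(C)CC[C@@](O)(C(C)C)[C@H]23)cc1O | target

Total step count: 16. Longest linear sequence: 15 steps (steps 1–13, 15 and 16); step 14 is a one-step side branch.

## Least certain steps

**Step 6 (key step).**
- Most likely problem: incomplete face selection in the cyclopropanation. Chiral dirhodium carboxylates are best understood with diazoacetates, and here the tether dictates the approach of the alkene, so the ligands may discriminate the two faces only partly.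
- Fallback: the cascade is run for chemical efficiency alone and enantiomeric purity is established by enzymatic kinetic resolution. It sets out from diol 16 of insufficient enantiomeric purity. Immobilised Candida antarctica lipase B with vinyl acetate in tert-butyl methyl ether should acetylate the secondary hydroxyl of the (8R) enantiomer preferentially (the large ring-fusion side and the medium methylene side fit the usual size rule), giving (1R,3aR,6R,8R,8aS)-1-hydroxy-3a,6-dimethyl-1-(propan-2-yl)decahydroazulen-8-yl acetate F1. F1 is separated from the unreacted antipode and cleaved with K2CO3 in methanol, which returns the route to 16.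

**Step 5.**
- Most likely problem: slow transfer to a ketone dienolate under amine base, with base-induced conjugation of 9 and cyclisation of 10 to a pyrazole during prolonged contact with DBU.
- Fallback: activate, then transfer. From 9, kinetic enolisation with LiN(SiMe3)2 at −78 °C and C-acylation with 2,2,2-trifluoroethyl trifluoroacetate gives (7E,9E)-3-ethenyl-1,1,1-trifluoro-7-methylundeca-7,9-diene-2,4-dione F2. F2 undergoes detrifluoroacetylative diazo transfer with methanesulfonyl azide, triethylamine and water in acetonitrile at 20 °C and rejoins the route at 10.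

**Step 7.**
- Most likely problem: poor facial selectivity in the borylcupration or in the protonation of the enolate, giving the trans-fused epimer at the ring-fusion carbon together with 14.
- Fallback: thermodynamic instead of kinetic control. The mixture containing 14 is silylated (tBuMe2SiCl, imidazole) to (3aS,6S,8R,8aS)-8-[(tert-butyldimethylsilyl)oxy]-3a,6-dimethyl-3,3a,6,7,8,8a-hexahydroazulen-1(2H)-one F3 and its ring-fusion epimer. These are equilibrated with DBU in toluene toward the cis-fused F3, which is expected to be the more stable for a cyclopentanone beside an angular methyl; the silyl ether prevents β-elimination. Bu4NF with AcOH then returns the route to 14.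

**Step 13.**
- Most likely problem: poor facial selectivity in the hydride addition, because the isopropyl group on the convex face of C3 may offset the screening of the concave face by the silyl ether.
- Fallback: chelation control. From 20, Bu4NF with AcOH gives (3R,3aR,8aR)-3-hydroxy-6,8a-dimethyl-3-(propan-2-yl)-2,3,3a,7,8,8a-hexahydroazulen-4(1H)-one F4. Reduction under Narasaka–Prasad conditions (Et2BOMe, NaBH4, THF–MeOH, −78 °C), in which a boron chelate between the C3 oxygen and the C4 carbonyl directs hydride to the face of H3a, should give the syn diol (3R,3aS,4R,8aR)-6,8a-dimethyl-3-(propan-2-yl)-1,2,3,3a,4,7,8,8a-octahydroazulene-3,4-diol F5. Its secondary hydroxyl alone is acylated with 24 through 25 as in step 15, giving (3R,3aS,4R,8aR)-3-hydroxy-6,8a-dimethyl-3-(propan-2-yl)-1,2,3,3a,4,7,8,8a-octahydroazulen-4-yl 3-[(tert-butyldimethylsilyl)oxy]-4-methoxybenzoate F6. Bu4NF with AcOH then gives 27, where the fallback rejoins the route.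

## Further compounds

F1 | step 6 | (1R,3aR,6R,8R,8aS)-1-hydroxy-3a,6-dimethyl-1-(propan-2-yl)decahydroazulen-8-yl acetate | O[C@@]1(C(C)C)CC[C@@]2(C)CC[C@@H](C)C[C@@H](OC(C)=O)[C@@H]12
F2 | step 5 | (7E,9E)-3-ethenyl-1,1,1-trifluoro-7-methylundeca-7,9-diene-2,4-dione | C=CC(C(=O)C(F)(F)F)C(=O)CC/C(C)=C/C=C/C
F3 | step 7 | (3aS,6S,8R,8aS)-8-[(tert-butyldimethylsilyl)oxy]-3a,6-dimethyl-3,3a,6,7,8,8a-hexahydroazulen-1(2H)-one | O=C1CC[C@@]2(C)C=C[C@@H](C)C[C@@H](O[Si](C)(C)C(C)(C)C)[C@@H]12
F4 | step 13 | (3R,3aR,8aR)-3-hydroxy-6,8a-dimethyl-3-(propan-2-yl)-2,3,3a,7,8,8a-hexahydroazulen-4(1H)-one | O[C@@]1(C(C)C)CC[C@@]2(C)CCC(C)=CC(=O)[C@@H]12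
F5 | step 13 | (3R,3aS,4R,8aR)-6,8a-dimethyl-3-(propan-2-yl)-1,2,3,3a,4,7,8,8a-octahydroazulene-3,4-diol | O[C@@]1(C(C)C)CC[C@@]2(C)CCC(C)=C[C@@H](O)[C@@H]12
F6 | step 13 | (3R,3aS,4R,8aR)-3-hydroxy-6,8a-dimethyl-3-(propan-2-yl)-1,2,3,3a,4,7,8,8a-octahydroazulen-4-yl 3-[(tert-butyldimethylsilyl)oxy]-4-methoxybenzoate | COc1ccc(C(=O)O[C@@H]2C=C(C)CC[C@]3(C)CC[C@@](O)(C(C)C)[C@H]23)cc1O[Si](C)(C)C(C)(C)C
A1 | alternative 1 | methyl (1R,3aS)-8-[(tert-butyldimethylsilyl)oxy]-3a-methyl-1-(propan-2-yl)-1-[(triethylsilyl)oxy]-1,2,3,3a,4,7-hexahydroazulene-6-carboxylate | COC(=O)C1=CC[C@]2(C)CC[C@@](O[Si](CC)(CC)CC)(C(C)C)C2=C(O[Si](C)(C)C(C)(C)C)C1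
A2 | alternative 1 | tert-butyl({1-[(5R)-2-methyl-5-(propan-2-yl)-5-[(triethylsilyl)oxy]cyclopent-1-en-1-yl]ethenyl}oxy)dimethylsilane | C=C(O[Si](C)(C)C(C)(C)C)C1=C(C)CC[C@@]1(O[Si](CC)(CC)CC)C(C)C
A3 | alternative 1 | methyl 2-diazobut-3-enoate | C=CC(=[N+]=[N-])C(=O)OC
A4 | alternative 2 | (3R,3aR,8aR)-3-hydroxy-6,8a-dimethyl-3-(propan-2-yl)-2,3,3a,7,8,8a-hexahydroazulen-4(1H)-one | O=C1C=C(C)CC[C@]2(C)CC[C@@](O)(C(C)C)[C@H]12
A5 | alternative 2 | 3,6-dimethylcyclohepta-2,6-dien-1-one | O=C1C=C(C)CCC(C)=C1
A6 | alternative 2 | 1-(propan-2-yl)cyclopropan-1-ol | CC(C)C1(O)CC1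
A7 | alternative 3 | (3R,3aR,6R,8aR)-3-[(tert-butyldimethylsilyl)oxy]-6,8a-dimethyloctahydroazulen-4(1H)-one | O=C1C[C@H](C)CC[C@]2(C)CC[C@@H](O[Si](C)(C)C(C)(C)C)[C@H]12
A8 | alternative 3 | trans-fused 3-[(tert-butyldimethylsilyl)oxy]-4a-hydroxy-6,8a-dimethyldecahydronaphthalen-4-yl methanesulfonate (4a-hydroxyl anti to the 8a-methyl, mesylate equatorial and syn to the 4a-hydroxyl) | CS(=O)(=O)O[C@H]1[C@H](O[Si](C)(C)C(C)(C)C)CC[C@@]2(C)CC[C@@H](C)C[C@]12O
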